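Minutes. The meeting opened on zeta's leftover: at the last reading, 40.0 s, target and decomposed reagent together left 19.5% of the charged substrate unaccounted for, and zeta is the flask asked about.

| flask | substrate | precatalyst | remark | time |
|---|---|---|---|---|
| zeta | 12 mM (fed, over 5.0 s) | 0.26 mM | the very flask that is asked about, followed so far |  |
| delta | 12 mM (fed, over 5.0 s) | 0.17 mM | run made earlier |  |
| flask | 12 mM (fed, over 5.0 s) | 0.26 mM |  | 3.0 min |

zeta run (percent of the substrate charged)

| time / s | target / % | decomposed reagent / % |
|---|---|---|
| 10.0 | 6.6 | 8.3 |
| 12.0 | 10.3 | 11.7 |
| 25.0 | 30.1 | 27.3 |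
| 40.0 | 42.6 | 37.9 |

delta run (percent of the substrate charged)

| time / min | target / % | decomposed reagent / % |
|---|---|---|
| 0.250 | 10.6 | 16.7 |
| 0.500 | 26.1 | 34.7 |
| 1.33 | 41.3 | 53.6 |
| 3.00 | 44.1 | 55.9 |

(scatter of a reading: 0.5 percentage points)

- concentration of target at 3.0 min, in mM
- concentration of decomposed reagent at 3.0 min, in mM



The chair pointed out that in delta the two products summed to 100% at 3.00 min, and so proposed to assume the same closure in zeta, leaving one question: how the leftover divides.

The kineticist, reckoning independently, took the branching ratio (selectivity factor) between target and decomposed reagent after the feed. In zeta, from 12.0 s to 40.0 s, it reads 1.23. The kineticist then defined g, that ratio divided by the precatalyst concentration c, which gives 4.74 /mM. Delta, a separate run at a lower c, reads 5.03 /mM, so the kineticist held g to be usable across these two precatalyst charges. Dividing the leftover at g·c gave 6.40 mM of target and 5.60 mM of decomposed reagent.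

The forecast, reported next, stands at 6.41 mM and 5.59 mM, on the ground that “target formation is first order in catalyst, while decomposition is independent of it”. These are its own figures, which differ slightly from the kineticist's.

The flask gives 6.42 mM of target and 5.52 mM of decomposed reagent.

    substrate → intermediate (k = 0.240 /s)
    catalyst + intermediate → catalyst + target (k = 200 /M/s)
    substrate + target → side product (k = 1.30 /M/s)
    precatalyst ⇌ catalyst (K = 1.30, k = 0.100 /s)
    intermediate → decomposed reagent (k = 0.0230 /s)

At 0.0940 min the flask's catalyst used intermediate at 0.81 of the rate of the intermediate's conversion into decomposed reagent, whereas with catalyst at 56.5% of the charge, at 1.50 min, that ratio computes to 1.28. The flask's end ratio of target to decomposed reagent, 1.16, lies below g·c, 1.23. With 0.16 mM of precatalyst, g·c is 0.758, and dividing the whole charge at that ratio estimates target at 5.18 mM; that neighbouring flask holds 5.03 mM.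

The data were generated by integration on assumed constants; noise was put on by code.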